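**Plan**
- Retrosynthesis cuts, in this order: the two C–O bonds of the C3/C4 oxirane, the C11 carbinol C–H, the C7–OAc bond, the lactone C12–O bond and the C16 oxygens. This leaves (R)-cembrene A, whose only ring C–C cut is C1–C2.
- Enabling feature (cembrane numbering: C1 = ring CH bearing C15, C16 = lactone carbonyl, C17 = exo-CH2): the fourteen-membered carbocycle C1–C14 is a geranylgeranyl chain closed at C1–C2. The oxirane (C3/C4), the acetoxy alcohol (C7/C8) and the lactone diol (C11/C12) sit on its three E-trisubstituted alkenes, and C15–C17 is the former isopropenyl group.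
- Forward: geranylgeraniol is diphosphorylated and a cembrene A synthase closes the carbocycle. The isopropenyl group becomes an acrylic acid, which first masks C3=C4 as a six-membered bromolactone; after double epoxidation and unmasking it closes the seven-membered lactone ring onto C12. The C3/C4 oxirane ring is made last.
- Stereochemistry: C1 from the enzyme; C3, C4, C7, C8 and C12 from epoxidations with the L-fructose-derived Shi ketone (C7 and C12 by SN2 inversion of the epoxides); C11 from a Felkin–Anh ketone reduction.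

Key step: step 3

Remark: the target is taken as (1R,3S,4S,7R,8S,11R,12R) in cembrane numbering, and a recombinant cembrene A synthase of the 1R series is taken to be available.

**Step 1**
Reactants: 1 geranylgeraniol
Product: 2 geranylgeranyl chloride
Conditions: NCS, Me2S, CH2Cl2, −40 to 0 °C
Reagents that add atoms: N-chlorosuccinimide, O=C1CCC(=O)N1Cl
Why: Corey–Kim chlorination turns the primary allylic alcohol into the chloride by SN2 displacement of the alkoxysulfonium ion, without allylic transposition or loss of the 2E geometry.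

**Step 2**
Reactants: 2 geranylgeranyl chloride
Product: 3 geranylgeranyl diphosphate (tris-ammonium salt)
Conditions: (n-Bu4N)3HP2O7, MeCN, rt; cation exchange (NH4+ form)
Reagents that add atoms: tris(tetrabutylammonium) hydrogen diphosphate, CCCC[N+](CCCC)(CCCC)CCCC.CCCC[N+](CCCC)(CCCC)CCCC.CCCC[N+](CCCC)(CCCC)CCCC.OP(=O)([O-])OP(=O)([O-])[O-]
Why: SN2 displacement of the primary allylic chloride by the weakly solvated diphosphate anion is the standard diphosphorylation of prenyl halides, and cation exchange gives the enzyme-compatible ammonium salt.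

**Step 3**
Reactants: 3 geranylgeranyl diphosphate (tris-ammonium salt)
Product: 4 (R)-cembrene A
Conditions: recombinant (R)-cembrene A synthase, MgCl2, Tris buffer pH 7.5, 30 °C, pentane overlay
Reagents that add atoms: none
Why: Mg2+-assisted ionisation of the allylic diphosphate gives the C2–C4 allyl cation; C1 of the distal C1=C15 alkene attacks the primary terminus C2, forming the C1–C2 bond, and the tertiary C15 cation loses a C17 proton to give the isopropenyl group. The closest known reaction type is the class 1 terpene synthase cyclisation of geranylgeranyl diphosphate to cembrene A, which is established enzymology. The fourteen-membered ring closes exo with respect to the attacking alkene (C15 ends outside the ring) and endo with respect to the allyl cation, so the 3E alkene stays in the ring. The new stereocenter C1 is set by the enantioface of the C1=C15 alkene that the active site exposes, which is why a synthase of the 1R series is required. The step needs macrocyclisation over water capture or elimination to acyclic products, and it must keep the three E alkenes; the pre-organising hydrophobic active site, which replaces high dilution, should secure both.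

**Step 4**
Reactants: 4 (R)-cembrene A
Product: 7 (1R)-cembra-3E,7E,11E,15(17)-tetraen-16-ol, via allyllithium 5 (not isolated), via allylboronate 6 (not isolated)
Conditions: n-BuLi, TMEDA, hexane, rt; B(OMe)3, −78 °C; H2O2, aq NaOH, 0 °C
Reagents that add atoms: n-butyllithium, [Li]CCCC (Li of 5); trimethyl borate, COB(OC)OC (boryl group of 6); hydrogen peroxide, OO (oxygen of 7)
Why: kinetic allylic metalation removes a proton from the methyl of the 1,1-disubstituted alkene (least substituted allyl anion, as known for limonene) rather than from the ring allylic positions, and the symmetric 2-substituted allyl anion is borylated and oxidised to the primary allylic alcohol with C1 untouched.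

**Step 5**
Reactants: 7 (1R)-cembra-3E,7E,11E,15(17)-tetraen-16-ol
Product: 8 (1R)-cembra-3E,7E,11E,15(17)-tetraen-16-al
Conditions: MnO2, CH2Cl2, rt
Reagents that add atoms: none
Why: MnO2 oxidises only the allylic alcohol to the enal (allylic alcohol oxidation) and leaves the isolated ring alkenes alone.

**Step 6**
Reactants: 8 (1R)-cembra-3E,7E,11E,15(17)-tetraen-16-al
Product: 9 (1R)-cembra-3E,7E,11E,15(17)-tetraen-16-oic acid
Conditions: NaClO2, NaH2PO4, 2-methyl-2-butene, t-BuOH/H2O, 0 °C to rt
Reagents that add atoms: sodium chlorite, [Na+].[O-]Cl=O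
Why: Pinnick oxidation converts the enal into the acrylic acid while the excess scavenger alkene intercepts HOCl before it can reach the ring alkenes.

**Step 7**
Reactants: 9 (1R)-cembra-3E,7E,11E,15(17)-tetraen-16-oic acid
Product: 10 (1R,3R,4S)-4-bromocembra-7E,11E,15(17)-trien-16,3-olide
Conditions: KHCO3, NBS, THF, −20 °C, dark
Reagents that add atoms: N-bromosuccinimide, O=C1CCC(=O)N1Br
Why: in this bromolactonisation the bromonium ion is passed reversibly among the alkenes and is trapped through the only six-membered closure available, the carboxylate attacking C3 anti to bromine (6-exo, chair, cis-lactone, temporary centers C3 R and C4 S); seven-membered closure onto C12 is much slower, and any regio- or stereoisomer of this mask would give the same alkene acid in step 9.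

**Step 8**
Reactants: 10 (1R,3R,4S)-4-bromocembra-7E,11E,15(17)-trien-16,3-olide
Product: 11 (1R,3R,4S,7S,8S,11S,12S)-4-bromo-7,8:11,12-diepoxycembr-15(17)-en-16,3-olide
Conditions: L-fructose-derived Shi ketone, KHSO5 (as 2KHSO5·KHSO4·K2SO4), NaHCO3, MeCN/aq Na2EDTA, 0 °C
Reagents that add atoms: potassium peroxymonosulfate, [K+].[O-]S(=O)(=O)OO
Why: Shi epoxidation through the spiro transition state of the chiral dioxirane sets C7, C8, C11 and C12 (all S) under reagent control on the two remaining electron-rich E-trisubstituted alkenes; the acrylate is too electron-poor to react and the near-neutral buffer spares the lactone.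

**Step 9**
Reactants: 11 (1R,3R,4S,7S,8S,11S,12S)-4-bromo-7,8:11,12-diepoxycembr-15(17)-en-16,3-olide
Product: 14 (1R,7S,8S,12R)-7,8-epoxy-11-oxocembra-3E,15(17)-dien-16,12-olide, via diepoxy acid 12 (not isolated), via hydroxy lactone 13 (not isolated)
Conditions: Zn dust, NH4Cl, THF/EtOH, 0 °C; PhMe (high dilution), 40 °C; Dess–Martin periodinane, NaHCO3, CH2Cl2, 0 °C
Reagents that add atoms: none
Why: zinc-mediated reductive β-elimination (Boord-type opening of the halolactone) should return the 3E alkene and the acid, which opens the only epoxide within reach by 7-exo attack at tertiary C12 with inversion (12R, leaving 11S-OH); Dess–Martin oxidation then removes the C11 hydroxyl before it can attack the 7,8-epoxide and readies C11 for resetting.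

**Step 10**
Reactants: 14 (1R,7S,8S,12R)-7,8-epoxy-11-oxocembra-3E,15(17)-dien-16,12-olide
Product: 15 (1R,7R,8S,12R)-7-acetoxy-8-hydroxy-11-oxocembra-3E,15(17)-dien-16,12-olide
Conditions: CsOAc, AcOH, DMF, 80 °C
Reagents that add atoms: cesium acetate, CC(=O)[O-].[Cs+] (acetic acid, CC(=O)O, supplies the proton)
Why: carboxylate opening of the trisubstituted epoxide under non-acidic SN2 conditions should occur at the less substituted C7 with inversion (7R) and keep the tertiary C8–O bond (8S), giving the hydroxy acetate directly with no other epoxide or free secondary hydroxyl present to compete.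

**Step 11**
Reactants: 15 (1R,7R,8S,12R)-7-acetoxy-8-hydroxy-11-oxocembra-3E,15(17)-dien-16,12-olide
Product: 16 (1R,7R,8S,11R,12R)-7-acetoxy-8,11-dihydroxycembra-3E,15(17)-dien-16,12-olide
Conditions: NaBH4, CeCl3·7H2O, MeOH, −78 °C
Reagents that add atoms: none
Why: in this Luche reduction the polar Felkin–Anh model (hydride anti to the C12–O bond, passing the C12 methyl) predicts the 11R alcohol syn to the lactone oxygen, while CeCl3 and low temperature protect the methylene lactone and the acetate.

**Step 12**
Reactants: 16 (1R,7R,8S,11R,12R)-7-acetoxy-8,11-dihydroxycembra-3E,15(17)-dien-16,12-olide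
Product: 17 CNP0174704.2
Conditions: L-fructose-derived Shi ketone, KHSO5 (as 2KHSO5·KHSO4·K2SO4), NaHCO3, MeCN/aq Na2EDTA, 0 °C
Reagents that add atoms: potassium peroxymonosulfate, [K+].[O-]S(=O)(=O)OO
Why: Shi epoxidation of the last electron-rich alkene sets C3 and C4 (both S) by the same spiro transition state as in step 8, the acrylate again being inert and the buffered pH sparing acetate and lactone.

**Compound list**
1 | geranylgeraniol | CC(C)=CCC/C(C)=C/CC/C(C)=C/CC/C(C)=C/CO | starting material
2 | geranylgeranyl chloride | CC(C)=CCC/C(C)=C/CC/C(C)=C/CC/C(C)=C/CCl | intermediate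
3 | geranylgeranyl diphosphate (isolated as tris-ammonium salt, drawn as free acid) | CC(C)=CCC/C(C)=C/CC/C(C)=C/CC/C(C)=C/COP(=O)(O)OP(=O)(O)O | intermediate
4 | (R)-cembrene A, (1R,3E,7E,11E)-cembra-3,7,11,15(17)-tetraene | C=C(C)[C@@H]1CC/C(C)=C/CC/C(C)=C/CC/C(C)=C/C1 | intermediate
5 | C16 allyllithium of 4 | [Li]CC(=C)[C@@H]1CC/C(C)=C/CC/C(C)=C/CC/C(C)=C/C1 | intermediate (not isolated)
6 | dimethyl C16 allylboronate of 4 | COB(OC)CC(=C)[C@@H]1CC/C(C)=C/CC/C(C)=C/CC/C(C)=C/C1 | intermediate (not isolated)
7 | (1R,3E,7E,11E)-cembra-3,7,11,15(17)-tetraen-16-ol | C=C(CO)[C@@H]1CC/C(C)=C/CC/C(C)=C/CC/C(C)=C/C1 | intermediate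
8 | (1R,3E,7E,11E)-cembra-3,7,11,15(17)-tetraen-16-al | C=C(C=O)[C@@H]1CC/C(C)=C/CC/C(C)=C/CC/C(C)=C/C1 | intermediate
9 | (1R,3E,7E,11E)-cembra-3,7,11,15(17)-tetraen-16-oic acid | C=C(C(=O)O)[C@@H]1CC/C(C)=C/CC/C(C)=C/CC/C(C)=C/C1 | intermediate
10 | (1R,3R,4S,7E,11E)-4-bromocembra-7,11,15(17)-trien-16,3-olide (six-membered lactone, O on C3, Br on C4) | C=C1C(=O)O[C@@H]2C[C@H]1CC/C(C)=C/CC/C(C)=C/CC[C@]2(C)Br | intermediate
11 | (1R,3R,4S,7S,8S,11S,12S)-4-bromo-7,8:11,12-diepoxycembr-15(17)-en-16,3-olide | C=C1C(=O)O[C@@H]2C[C@H]1CC[C@]3(C)O[C@H]3CC[C@]3(C)O[C@H]3CC[C@]2(C)Br | intermediate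
12 | (1R,3E,7S,8S,11S,12S)-7,8:11,12-diepoxycembra-3,15(17)-dien-16-oic acid | C=C(C(=O)O)[C@@H]1CC[C@]2(C)O[C@H]2CC[C@]2(C)O[C@H]2CC/C(C)=C/C1 | intermediate (not isolated)
13 | (1R,3E,7S,8S,11S,12R)-7,8-epoxy-11-hydroxycembra-3,15(17)-dien-16,12-olide | C=C1C(=O)O[C@]2(C)CC[C@@H]1C/C=C(C)/CC[C@@H]3O[C@@]3(C)CC[C@@H]2O | intermediate (not isolated)
14 | (1R,3E,7S,8S,12R)-7,8-epoxy-11-oxocembra-3,15(17)-dien-16,12-olide | C=C1C(=O)O[C@]2(C)CC[C@@H]1C/C=C(C)/CC[C@@H]3O[C@@]3(C)CCC2=O | intermediate
15 | (1R,3E,7R,8S,12R)-7-acetoxy-8-hydroxy-11-oxocembra-3,15(17)-dien-16,12-olide | C=C1C(=O)O[C@]2(C)CC[C@@H]1C/C=C(C)/CC[C@@H](OC(C)=O)[C@@](C)(O)CCC2=O | intermediate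
16 | (1R,3E,7R,8S,11R,12R)-7-acetoxy-8,11-dihydroxycembra-3,15(17)-dien-16,12-olide | C=C1C(=O)O[C@]2(C)CC[C@@H]1C/C=C(C)/CC[C@@H](OC(C)=O)[C@@](C)(O)CC[C@H]2O | intermediate
17 | CNP0174704.2, (1R,3S,4S,7R,8S,11R,12R)-7-acetoxy-3,4-epoxy-8,11-dihydroxycembr-15(17)-en-16,12-olide | C=C1C(=O)O[C@]2(C)CC[C@@H]1C[C@@H]1O[C@@]1(C)CC[C@@H](OC(C)=O)[C@@](C)(O)CC[C@H]2O | target

Total step count: 12. Longest linear sequence: 12 steps (1 to 17).

**Steps most likely to fail**

Step 9. The zinc elimination may erode the E geometry of the regenerated C3=C4 alkene, and the new C11 hydroxyl may attack the 7,8-epoxide transannularly before it is oxidised. The fallback drops the bromolactone mask and sets out from acid 9. Shi epoxidation of its carboxylate with the L-fructose-derived ketone and KHSO5 would epoxidise all three ring alkenes to the triepoxy acid F1. Mild acidification and warming in dilute toluene should let the acid open the 11,12-epoxide at C12 to the diepoxy hydroxy lactone F2, which Dess–Martin periodinane would oxidise to the diepoxy keto lactone F3. CsOAc/AcOH would then open the 7,8-epoxide at C7 to the epoxy acetoxy ketone F4, and NaBH4/CeCl3·7H2O would reduce this to 17, where the fallback rejoins the route. This path has to rely on the acid preferring tertiary C12 over the 3,4-epoxide and on acetate preferring the unbranched C7 over the β-branched C3.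

Step 10. Acetate may attack tertiary C8, or the epoxide may eliminate to an allylic alcohol, instead of clean SN2 at C7. The fallback sets out from 14 and uses only Markovnikov openings. Dilute HClO4 in aqueous THF should open the epoxide at C8 with inversion to the (7S,8R)-diol F5. MsCl/Et3N would sulfonylate only the secondary hydroxyl to the 7-mesylate F6, and DBU would close the tertiary alkoxide onto C7 with inversion to the (7R,8R)-epoxide F7. A second acid hydrolysis at C8 would give the (7R,8S)-diol F8, and Ac2O/pyridine would acetylate its secondary hydroxyl to give 15.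

Step 11. Hydride may add from the wrong face of the macrocyclic ketone. The fallback sets out from 15. The 11S alcohol F9 from the reduction would be inverted by Mitsunobu reaction with chloroacetic acid (PPh3, DIAD) to the 11R chloroacetate F10. Brief NaHCO3 in aqueous MeOH at 0 °C should cleave this ester in the presence of the acetate and give 16.

**Further compounds**
F1 | step 9 | (1R,3S,4S,7S,8S,11S,12S)-3,4:7,8:11,12-triepoxycembr-15(17)-en-16-oic acid | C=C(C(=O)O)[C@@H]1CC[C@]2(C)O[C@H]2CC[C@]2(C)O[C@H]2CC[C@]2(C)O[C@H]2C1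
F2 | step 9 | (1R,3S,4S,7S,8S,11S,12R)-3,4:7,8-diepoxy-11-hydroxycembr-15(17)-en-16,12-olide | C=C1C(=O)O[C@]2(C)CC[C@@H]1C[C@@H]1O[C@@]1(C)CC[C@@H]3O[C@@]3(C)CC[C@@H]2O
F3 | step 9 | (1R,3S,4S,7S,8S,12R)-3,4:7,8-diepoxy-11-oxocembr-15(17)-en-16,12-olide | C=C1C(=O)O[C@]2(C)CC[C@@H]1C[C@@H]1O[C@@]1(C)CC[C@@H]3O[C@@]3(C)CCC2=O
F4 | step 9 | (1R,3S,4S,7R,8S,12R)-7-acetoxy-3,4-epoxy-8-hydroxy-11-oxocembr-15(17)-en-16,12-olide | C=C1C(=O)O[C@]2(C)CC[C@@H]1C[C@@H]1O[C@@]1(C)CC[C@@H](OC(C)=O)[C@@](C)(O)CCC2=O
F5 | step 10 | (1R,3E,7S,8R,12R)-7,8-dihydroxy-11-oxocembra-3,15(17)-dien-16,12-olide | C=C1C(=O)O[C@]2(C)CC[C@@H]1C/C=C(C)/CC[C@H](O)[C@](C)(O)CCC2=O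
F6 | step 10 | 7-O-methanesulfonate of F5 | C=C1C(=O)O[C@]2(C)CC[C@@H]1C/C=C(C)/CC[C@H](OS(C)(=O)=O)[C@](C)(O)CCC2=O
F7 | step 10 | (1R,3E,7R,8R,12R)-7,8-epoxy-11-oxocembra-3,15(17)-dien-16,12-olide | C=C1C(=O)O[C@]2(C)CC[C@@H]1C/C=C(C)/CC[C@H]3O[C@]3(C)CCC2=O
F8 | step 10 | (1R,3E,7R,8S,12R)-7,8-dihydroxy-11-oxocembra-3,15(17)-dien-16,12-olide | C=C1C(=O)O[C@]2(C)CC[C@@H]1C/C=C(C)/CC[C@@H](O)[C@@](C)(O)CCC2=O
F9 | step 11 | (1R,3E,7R,8S,11S,12R)-7-acetoxy-8,11-dihydroxycembra-3,15(17)-dien-16,12-olide (11-epimer of 16) | C=C1C(=O)O[C@]2(C)CC[C@@H]1C/C=C(C)/CC[C@@H](OC(C)=O)[C@@](C)(O)CC[C@@H]2O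
F10 | step 11 | 11R chloroacetate of 16 | C=C1C(=O)O[C@]2(C)CC[C@@H]1C/C=C(C)/CC[C@@H](OC(C)=O)[C@@](C)(O)CC[C@H]2OC(=O)CCl
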